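I ran the same charge for 4.0 h at two temperatures, and I wanted to know what would hold the most starting material at the end of each run.

- Wednesday's: starting material 0.25 M; reagent 5.00 equiv; temperature 110 °C; time 4.0 h
- Tuesday's: starting material 0.25 M; reagent 5.00 equiv; temperature 135 °C; time 4.0 h

    starting material + reagent ⇌ intermediate (K1 = 8.4 M⁻¹, k1 = 2.71 × 10⁻⁵ M⁻¹ s⁻¹, Ea1 = 105 kJ mol⁻¹, ΔH1 = −82.0 kJ mol⁻¹)
    reagent + by-product ⇌ idle adduct, settled at all times (K2 = 0.20 M⁻¹, ΔH2 = −28.0 kJ mol⁻¹)
    intermediate ⇌ target + by-product (K3 = 0.0973 M, k3 = 1.20 × 10⁻⁴ s⁻¹, Ea3 = 114 kJ mol⁻¹, ΔH3 = −39.0 kJ mol⁻¹)
    starting material + target → side product (k4 = 4.92 × 10⁻⁴ M⁻¹ s⁻¹, Ea4 = 68.0 kJ mol⁻¹)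
    (constants at 110 °C)

- in percentages every species weighs as the starting material in it: one side product counts as two
- for by-product the idle adduct is counted in
- the list of constants is for 110 °C, to be carried to other temperatures by the activation energies and enthalpies

1. which of these there is most of at the end, counted by the starting material in it, Wednesday's (starting material / side product / intermediate / target)
2. which of these there is most of at the end, counted by the starting material in it, Tuesday's (starting material / side product / intermediate / target)
3. amount of the one of these that there is most of at the end, in percent of the starting material charged, Wednesday's
4. amount of the one of these that there is most of at the end, in percent of the starting material charged, Tuesday's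

Two numbers sat badly together. On Wednesday's flask the constant of the first step times the reagent as charged came to 10, so that step taken by itself, at balance and with the reagent as charged, stood at ten times as much intermediate as starting material. Yet the rate constant of that same step was a mere 2.71 × 10⁻⁵ M⁻¹ s⁻¹.

A balance says where a flask is heading, not how soon it gets there, so I turned the rate constant into a time. I called it τ, the first-step half-time: the time in which the reagent, held at its charge, halves the starting material by the forward step alone, the way back not counted. With the reagent in excess this is the usual pseudo-first-order view. On Wednesday's flask τ was 5.68 h, longer than the run of 4.0 h. I therefore reckoned 61.4% of the starting material left. The other species share the rest, so my answer for the most on Wednesday's was starting material.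

Carried to Tuesday's temperature by the activation energy, τ shrank to 0.755 h, and 5.30 such half-times fit into that run. So I did not expect starting material to lead on Tuesday's, but τ named no leader for that flask, and my reckoning stopped there.

The forecast gave starting material at 56% (53% to 59%) for Wednesday's, which is lower than my figure. For Tuesday's it gave side product at 50% (42% to 58%), because “the only irreversible exit, starting material plus target, drains the pool into side product”.

For Wednesday's the simulation gave starting material at 57.3%, as forecast. For Tuesday's it gave side product at 49.8%, as forecast too.

The difference in temperature is the main reason for Tuesday's low starting material: 12.0% at the end, against 57.3% at Wednesday's temperature. Early in Tuesday's run, after 0.800 h, τ gave 48.0% and the flask held 47.9%. Wednesday's answer turned with time: left until 10 h, that flask led with side product at 42.9%. Carried down to 85 °C, τ became 56.7 h, which gave 95.2% left after 4.0 h, and that neighbour flask held 95.2%.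

(The constants stand for no real mixture; the flask was simulated.)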